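Ring B, the hexasubstituted central ring (C1 carboxyl, C2 and C4 oxygen, C3, C5 and C6 methyl), is cut across B1–B6 and B3–B4. In one operation a Michael addition followed by a Claisen ring closure joins two acyclic commercial esters, tert-butyl 3-oxopentanoate (supplying B1–B3 and the C3 methyl) and ethyl tiglate (supplying B4–B6 and the C5 and C6 methyls), into a 2,4-dioxocyclohexanecarboxylate in which every ring B substituent already sits at its final position; dehydrogenation then gives the resorcylate. Rings C and A, both from 2,5-dimethylresorcinol, are attached by acylation of the unchelated para hydroxyls, ring A as its aldehyde.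

Key step: step 1

Remark: compounds 1, 2 and 6 are taken as purchasable; dione 4 is carried forward as its mixture of diastereomers and enol tautomers, since all of its sp3 centres are erased in step 2 and the target has no stereocentre.

Step 1
Reactants: 1 tert-butyl 3-oxopentanoate; 2 ethyl tiglate
Product: 4 tert-butyl 3,5,6-trimethyl-2,4-dioxocyclohexane-1-carboxylate, via Michael adduct 3 (not isolated)
Conditions: KOC(CH3)3 (1.2 equiv), 2 (1.3 equiv), t-BuOH (concentrated), reflux; then cold 1 M HCl
Reagents that add atoms: none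
Why: The potassium enolate of 1 adds through its doubly activated carbon to the beta-carbon of 2 (Michael addition, bond B1–B6), adduct 3 equilibrates under alkoxide to the enolate on the ethyl side of the ketone, and this enolate attacks the ethyl ester in a Claisen (Dieckmann-type) condensation that forms B3–B4 and expels ethoxide. The closest known reaction type is the Michael–Claisen annulation of beta-keto esters with crotonate esters to dihydroresorcylates. The single ring closes in a 6-(enolendo)-exo-trig mode. No stereocentre needs control, because the four sp3 centres of 4 arise as a mixture and all vanish on aromatisation. The step needs closure from the ethyl-side enolate onto the ethyl ester, and the substrate secures this because the tert-butyl ester is too hindered to act as acceptor (and cannot be scrambled by tert-butoxide) while every other enolate–ester pairing would give a four-membered ring. Deprotonation of the acidic 1,3-dione by the stoichiometric base removes 4 from the equilibria and should pull the sluggish addition to the alpha-substituted acceptor forward.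

Step 2
Reactants: 4 tert-butyl 3,5,6-trimethyl-2,4-dioxocyclohexane-1-carboxylate
Product: 5 tert-butyl 2,4-dihydroxy-3,5,6-trimethylbenzoate
Conditions: Pd(OCOCF3)2 (5 mol%), 2-(dimethylamino)pyridine (10 mol%), TsOH·H2O (20 mol%), O2 (1 atm), DMSO, 80 °C
Reagents that add atoms: none
Why: Palladium-catalysed aerobic dehydrogenation of a cyclohexanone to a phenol: palladation at C5 of the C4 ketone enol, beta-hydride elimination toward C6 and tautomerisation of the resulting cyclohexenedione should give the aromatic resorcylate, with O2 reoxidising the palladium hydride and the buffered sub-stoichiometric acid in DMSO expected to spare the tert-butyl ester.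

Step 3
Reactants: 6 2,5-dimethylresorcinol
Product: 8 2,4-dihydroxy-3,6-dimethylbenzaldehyde, via iminium chloride 7 (not isolated)
Conditions: POCl3 (1.2 equiv), DMF (3 equiv), MeCN, 0 °C to rt; then H2O, 50 °C
Reagents that add atoms: N,N-dimethylformamide CN(C)C=O; water O
Why: Vilsmeier–Haack formylation of an electron-rich resorcinol, in which C4 and C6 of 6 are the only free positions, are equivalent by symmetry and are each ortho to one hydroxyl and para to the other, so a single aldehyde should result after hydrolysis of iminium salt 7.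

Step 4
Reactants: 8 2,4-dihydroxy-3,6-dimethylbenzaldehyde
Product: 9 2,4-bis(benzyloxy)-3,6-dimethylbenzaldehyde
Conditions: BnBr (2.4 equiv), K2CO3 (3 equiv), DMF, 60 °C
Reagents that add atoms: benzyl bromide BrCc1ccccc1
Why: Williamson ether synthesis, in which excess benzyl bromide and carbonate in warm DMF should alkylate both the free and the chelated phenoxide of an aldehyde that has no enolisable position.

Step 5
Reactants: 9 2,4-bis(benzyloxy)-3,6-dimethylbenzaldehyde
Product: 10 2,4-bis(benzyloxy)-3,6-dimethylbenzoic acid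
Conditions: NaClO2, NaH2PO4, 2-methyl-2-butene, t-BuOH/THF/H2O, rt
Reagents that add atoms: sodium chlorite [Na+].[O-]Cl=O
Why: Pinnick oxidation, in which chlorous acid converts the hindered aryl aldehyde to the acid without touching the benzyl ethers while 2-methyl-2-butene traps the hypochlorous acid that could otherwise chlorinate the electron-rich ring.

Step 6
Reactants: 10 2,4-bis(benzyloxy)-3,6-dimethylbenzoic acid; 5 tert-butyl 2,4-dihydroxy-3,5,6-trimethylbenzoate
Product: 12 tert-butyl 4-{[2,4-bis(benzyloxy)-3,6-dimethylbenzoyl]oxy}-2-hydroxy-3,5,6-trimethylbenzoate, via acid chloride 11 (not isolated)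
Conditions: 10, (COCl)2, cat. DMF, CH2Cl2, 0 °C to rt, evaporate; 5, NaH (1.0 equiv), THF/DMF, 0 °C; then 11, 0 °C to rt
Reagents that add atoms: none
Why: Acid chloride formation followed by O-acylation of a phenoxide, in which one equivalent of NaH removes the more acidic C4–OH proton of ring B (para to the ester) while the C2–OH stays locked in its hydrogen bond to the ester carbonyl, and the alkoxy-stabilised di-ortho-substituted aroyl chloride reacts through an acylium-like transition state that should tolerate the two flanking methyls.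

Step 7
Reactants: 12 tert-butyl 4-{[2,4-bis(benzyloxy)-3,6-dimethylbenzoyl]oxy}-2-hydroxy-3,5,6-trimethylbenzoate
Product: 13 tert-butyl 4-{[2,4-bis(benzyloxy)-3,6-dimethylbenzoyl]oxy}-2-methoxy-3,5,6-trimethylbenzoate
Conditions: MeI (3 equiv), Cs2CO3 (1.5 equiv), DMF, rt
Reagents that add atoms: iodomethane CI
Why: Williamson O-methylation of the remaining chelated phenol through its caesium phenoxide, with the tert-butyl ester and the doubly shielded depside ester being poor electrophiles toward carbonate and the ester lying meta to the phenoxide so that no acyl shift is possible.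

Step 8
Reactants: 13 tert-butyl 4-{[2,4-bis(benzyloxy)-3,6-dimethylbenzoyl]oxy}-2-methoxy-3,5,6-trimethylbenzoate
Product: 14 4-{[2,4-bis(benzyloxy)-3,6-dimethylbenzoyl]oxy}-2-methoxy-3,5,6-trimethylbenzoic acid
Conditions: TFA/CH2Cl2 (1:4), 0 °C to rt
Reagents that add atoms: none
Why: Acidolysis of a tert-butyl ester by alkyl–oxygen cleavage with loss of 2-methylpropene, which needs no nucleophile at the hindered carbonyl and should leave the aryl ester and the benzyl ethers untouched at low temperature.

Step 9
Reactants: 14 4-{[2,4-bis(benzyloxy)-3,6-dimethylbenzoyl]oxy}-2-methoxy-3,5,6-trimethylbenzoic acid; 8 2,4-dihydroxy-3,6-dimethylbenzaldehyde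
Product: 16 4-formyl-3-hydroxy-2,5-dimethylphenyl 4-{[2,4-bis(benzyloxy)-3,6-dimethylbenzoyl]oxy}-2-methoxy-3,5,6-trimethylbenzoate, via acid chloride 15 (not isolated)
Conditions: 14, (COCl)2, cat. DMF, CH2Cl2, 0 °C to rt, evaporate; 8, NaH (1.0 equiv), THF, 0 °C; then 15, 0 °C to rt
Reagents that add atoms: none
Why: Acid chloride formation and regioselective phenoxide O-acylation as in step 6, in which the C4–OH of 8 (para to the formyl group) is deprotonated by one equivalent of NaH and acylated whereas the C2–OH remains chelated to the aldehyde.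

Step 10
Reactants: 16 4-formyl-3-hydroxy-2,5-dimethylphenyl 4-{[2,4-bis(benzyloxy)-3,6-dimethylbenzoyl]oxy}-2-methoxy-3,5,6-trimethylbenzoate
Product: 17 4-formyl-3-methoxy-2,5-dimethylphenyl 4-{[2,4-bis(benzyloxy)-3,6-dimethylbenzoyl]oxy}-2-methoxy-3,5,6-trimethylbenzoate
Conditions: MeI (3 equiv), K2CO3 (1.5 equiv), DMF, rt
Reagents that add atoms: iodomethane CI
Why: Williamson O-methylation of the salicylaldehyde-type hydroxyl, in which mild carbonate at room temperature should not attack the aryl esters because each ester carbonyl is flanked by two ortho substituents.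

Step 11
Reactants: 17 4-formyl-3-methoxy-2,5-dimethylphenyl 4-{[2,4-bis(benzyloxy)-3,6-dimethylbenzoyl]oxy}-2-methoxy-3,5,6-trimethylbenzoate
Product: 18 4-[(4-{[2,4-bis(benzyloxy)-3,6-dimethylbenzoyl]oxy}-2-methoxy-3,5,6-trimethylbenzoyl)oxy]-2-methoxy-3,6-dimethylbenzoic acid
Conditions: NaClO2, NaH2PO4, 2-methyl-2-butene, t-BuOH/THF/H2O, rt
Reagents that add atoms: sodium chlorite [Na+].[O-]Cl=O
Why: Pinnick oxidation of the ring A aldehyde to the carboxylic acid under weakly acidic buffered conditions that should not hydrolyse aryl esters, with the alkene scavenger protecting the benzyloxy-substituted ring C from chlorination.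

Step 12
Reactants: 18 4-[(4-{[2,4-bis(benzyloxy)-3,6-dimethylbenzoyl]oxy}-2-methoxy-3,5,6-trimethylbenzoyl)oxy]-2-methoxy-3,6-dimethylbenzoic acid
Product: 19 4-[(4-{[2,4-dihydroxy-3,6-dimethylbenzoyl]oxy}-2-methoxy-3,5,6-trimethylbenzoyl)oxy]-2-methoxy-3,6-dimethylbenzoic acid
Conditions: H2 (1 atm), 10% Pd/C, EtOAc/THF, rt
Reagents that add atoms: none
Why: Catalytic hydrogenolysis of the two benzyl aryl ethers, a neutral deprotection that should leave both depside esters, the methyl ethers and the free acid unchanged and deliver the target.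

Compound list
1 | tert-butyl 3-oxopentanoate | CCC(=O)CC(=O)OC(C)(C)C | starting material
2 | ethyl tiglate, ethyl (E)-2-methylbut-2-enoate | C/C=C(\C)C(=O)OCC | starting material
3 | Michael adduct 1-tert-butyl 5-ethyl 3,4-dimethyl-2-propanoylpentanedioate (mixture of diastereomers, in situ) | CCC(=O)C(C(=O)OC(C)(C)C)C(C)C(C)C(=O)OCC | intermediate
4 | tert-butyl 3,5,6-trimethyl-2,4-dioxocyclohexane-1-carboxylate (mixture of diastereomers and enol tautomers) | CC1C(=O)C(C)C(=O)C(C(=O)OC(C)(C)C)C1C | intermediate
5 | tert-butyl 2,4-dihydroxy-3,5,6-trimethylbenzoate | Cc1c(C)c(C(=O)OC(C)(C)C)c(O)c(C)c1O | intermediate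
6 | 2,5-dimethylresorcinol | Cc1cc(O)c(C)c(O)c1 | starting material
7 | N-[(2,4-dihydroxy-3,6-dimethylphenyl)methylidene]-N-methylmethanaminium chloride (in situ) | Cc1cc(O)c(C)c(O)c1C=[N+](C)C.[Cl-] | intermediate
8 | 2,4-dihydroxy-3,6-dimethylbenzaldehyde | Cc1cc(O)c(C)c(O)c1C=O | intermediate
9 | 2,4-bis(benzyloxy)-3,6-dimethylbenzaldehyde | Cc1cc(OCc2ccccc2)c(C)c(OCc2ccccc2)c1C=O | intermediate
10 | 2,4-bis(benzyloxy)-3,6-dimethylbenzoic acid | Cc1cc(OCc2ccccc2)c(C)c(OCc2ccccc2)c1C(=O)O | intermediate
11 | 2,4-bis(benzyloxy)-3,6-dimethylbenzoyl chloride (in situ) | Cc1cc(OCc2ccccc2)c(C)c(OCc2ccccc2)c1C(=O)Cl | intermediate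
12 | tert-butyl 4-{[2,4-bis(benzyloxy)-3,6-dimethylbenzoyl]oxy}-2-hydroxy-3,5,6-trimethylbenzoate | Cc1cc(OCc2ccccc2)c(C)c(OCc2ccccc2)c1C(=O)Oc1c(C)c(C)c(C(=O)OC(C)(C)C)c(O)c1C | intermediate
13 | tert-butyl 4-{[2,4-bis(benzyloxy)-3,6-dimethylbenzoyl]oxy}-2-methoxy-3,5,6-trimethylbenzoate | Cc1cc(OCc2ccccc2)c(C)c(OCc2ccccc2)c1C(=O)Oc1c(C)c(C)c(C(=O)OC(C)(C)C)c(OC)c1C | intermediate
14 | 4-{[2,4-bis(benzyloxy)-3,6-dimethylbenzoyl]oxy}-2-methoxy-3,5,6-trimethylbenzoic acid | Cc1cc(OCc2ccccc2)c(C)c(OCc2ccccc2)c1C(=O)Oc1c(C)c(C)c(C(=O)O)c(OC)c1C | intermediate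
15 | 4-{[2,4-bis(benzyloxy)-3,6-dimethylbenzoyl]oxy}-2-methoxy-3,5,6-trimethylbenzoyl chloride (in situ) | Cc1cc(OCc2ccccc2)c(C)c(OCc2ccccc2)c1C(=O)Oc1c(C)c(C)c(C(=O)Cl)c(OC)c1C | intermediate
16 | 4-formyl-3-hydroxy-2,5-dimethylphenyl 4-{[2,4-bis(benzyloxy)-3,6-dimethylbenzoyl]oxy}-2-methoxy-3,5,6-trimethylbenzoate | Cc1cc(OCc2ccccc2)c(C)c(OCc2ccccc2)c1C(=O)Oc1c(C)c(C)c(C(=O)Oc2cc(C)c(C=O)c(O)c2C)c(OC)c1C | intermediate
17 | 4-formyl-3-methoxy-2,5-dimethylphenyl 4-{[2,4-bis(benzyloxy)-3,6-dimethylbenzoyl]oxy}-2-methoxy-3,5,6-trimethylbenzoate | Cc1cc(OCc2ccccc2)c(C)c(OCc2ccccc2)c1C(=O)Oc1c(C)c(C)c(C(=O)Oc2cc(C)c(C=O)c(OC)c2C)c(OC)c1C | intermediate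
18 | 4-[(4-{[2,4-bis(benzyloxy)-3,6-dimethylbenzoyl]oxy}-2-methoxy-3,5,6-trimethylbenzoyl)oxy]-2-methoxy-3,6-dimethylbenzoic acid | Cc1cc(OCc2ccccc2)c(C)c(OCc2ccccc2)c1C(=O)Oc1c(C)c(C)c(C(=O)Oc2cc(C)c(C(=O)O)c(OC)c2C)c(OC)c1C | intermediate
19 | 4-[(4-{[2,4-dihydroxy-3,6-dimethylbenzoyl]oxy}-2-methoxy-3,5,6-trimethylbenzoyl)oxy]-2-methoxy-3,6-dimethylbenzoic acid (CNP0425440.0, achiral) | COc1c(C)c(OC(=O)c2c(C)c(C)c(OC(=O)c3c(C)cc(O)c(C)c3O)c(C)c2OC)cc(C)c1C(=O)O | target

Total step count: 12.
Longest linear sequence: 10 steps (steps 3, 4, 5, 6, 7, 8, 9, 10, 11 and 12, from 2,5-dimethylresorcinol). The line through the key step has 9 steps (1, 2, 6 to 12).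

Steps most likely to fail

Step 1. The conjugate addition to the alpha,beta-dimethyl-substituted acrylate may stall, so that gamma-deprotonation and deconjugation of the tiglate or retro-Claisen fragmentation of the keto ester take over. The fallback builds the same ring with the donor and acceptor roles exchanged, forming B1–B6 and B2–B3 instead. It sets out from no numbered compound, because step 1 opens the route, and uses two purchasable partners: tert-butyl ethyl malonate F1 and (E)-4-methylhex-4-en-3-one F2, an enone far more electrophilic than a tiglate. Catalytic NaOC2H5 in EtOH at room temperature should give the Michael adduct 1-tert-butyl 3-ethyl 2-(3-methyl-4-oxohexan-2-yl)propanedioate F3. Stoichiometric KOC(CH3)3 in t-BuOH at reflux should then close the ring by Claisen attack of the ethyl-ketone enolate on the ethyl ester, and acidification returns the route to compound 4.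

Step 2. The chelating dione enolate may sequester the palladium catalyst, or acid at 80 °C may strip isobutene from the beta-keto ester, which would then decarboxylate. The fallback replaces metal catalysis by quinone dehydrogenation. From compound 4, DDQ (1.2 equiv) in 1,4-dioxane at room temperature to 60 °C should abstract hydride from the dienol tautomer at C5/C6 under essentially neutral conditions, and loss of a proton then gives compound 5 directly.

Step 6. Acylation at the hydroxyl flanked by two methyls may be incomplete, or selectivity may erode through over-acylation at the chelated hydroxyl once forcing conditions are applied. The fallback gives up the direct selective acylation and differentiates the two hydroxyls first. From compound 5, BnBr (1.05 equiv) and K2CO3 in acetone at reflux should benzylate only the unchelated hydroxyl to give tert-butyl 4-(benzyloxy)-2-hydroxy-3,5,6-trimethylbenzoate F4. MeI and Cs2CO3 in DMF should then give tert-butyl 4-(benzyloxy)-2-methoxy-3,5,6-trimethylbenzoate F5. Hydrogenolysis (H2, 10% Pd/C, EtOAc) should free tert-butyl 4-hydroxy-2-methoxy-3,5,6-trimethylbenzoate F6. Its sodium phenoxide (NaH, DMF) can then be driven to completion with an excess of acid chloride 11 and warming, since no second hydroxyl remains, which rejoins the route at compound 13.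

Further compounds
F1 | step 1 | tert-butyl ethyl malonate | CCOC(=O)CC(=O)OC(C)(C)C
F2 | step 1 | (E)-4-methylhex-4-en-3-one | CCC(=O)/C(C)=C/C
F3 | step 1 | 1-tert-butyl 3-ethyl 2-(3-methyl-4-oxohexan-2-yl)propanedioate | CCC(=O)C(C)C(C)C(C(=O)OCC)C(=O)OC(C)(C)C
F0 | step 2 | none | none
F4 | step 6 | tert-butyl 4-(benzyloxy)-2-hydroxy-3,5,6-trimethylbenzoate | Cc1c(C)c(C(=O)OC(C)(C)C)c(O)c(C)c1OCc1ccccc1
F5 | step 6 | tert-butyl 4-(benzyloxy)-2-methoxy-3,5,6-trimethylbenzoate | Cc1c(C)c(C(=O)OC(C)(C)C)c(OC)c(C)c1OCc1ccccc1
F6 | step 6 | tert-butyl 4-hydroxy-2-methoxy-3,5,6-trimethylbenzoate | Cc1c(C)c(C(=O)OC(C)(C)C)c(OC)c(C)c1O
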